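The route builds ring A by polyketide-style folding, once ring B, the stereocentre and the Z-alkene chain are in place. Ring A carries two meta oxygens (on C1 and C3) and the chain on C5, between the ring CH atoms C4 and C6. This is the pattern a 3,5,7-triketo ester gives when its C2 closes onto the C7 ketone. A diketo-dioxinone bearing the brominated, protected ring B is heated with methanol and treated with Cs2CO3: one operation unmasks the tetraketide and closes ring A as a resorcylate. Decarboxylation then leaves a symmetric resorcinol for Ullmann macro-etherification and a single fluoride deprotection.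

Key step: step 12

Remark: the SMILES is read as the (R) carbinol with a Z alkene; methyl 4-bromo-3,5-dihydroxybenzoate is taken as a catalogue compound (otherwise the Fischer ester of the equally available acid). Abbreviations: SEM = 2-(trimethylsilyl)ethoxymethyl; TIPS = triisopropylsilyl; ArB = 4-bromo-3,5-bis(SEM-oxy)phenyl, the ring B unit.

Step 1
Reactants: 1 methyl 4-bromo-3,5-dihydroxybenzoate
Product: 2 methyl 4-bromo-3,5-bis{[2-(trimethylsilyl)ethoxy]methoxy}benzoate
Conditions: SEMCl (2.5 equiv), iPr2NEt (3 equiv), CH2Cl2, 0 to 23 °C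
Reagents that add atoms: 2-(trimethylsilyl)ethoxymethyl chloride, C[Si](C)(C)CCOCCl
Why: Williamson-type O-alkylation of the two acidic phenols by the reactive α-chloro ether should give acetals that tolerate Grignard, amide-base, carbonate, hydroxide and copper conditions yet fall to fluoride at the end, so that no acid ever meets the ionisable benzylic carbinol.

Step 2
Reactants: 2 methyl 4-bromo-3,5-bis{[2-(trimethylsilyl)ethoxy]methoxy}benzoate
Product: 3 4-bromo-N-methoxy-N-methyl-3,5-bis{[2-(trimethylsilyl)ethoxy]methoxy}benzamide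
Conditions: MeNH(OMe)·HCl (1.5 equiv), iPrMgCl (3.0 equiv), THF, −20 to 0 °C; aq NH4Cl
Reagents that add atoms: N,O-dimethylhydroxylamine hydrochloride, CNOC.Cl
Why: Weinreb amide synthesis by aminolysis of the ester with the chloromagnesium amide made in the flask is fast at −20 °C, and since the N–H protons consume all of the iPrMgCl no bromine–magnesium exchange should occur at the aryl bromide.

Step 3
Reactants: 3 4-bromo-N-methoxy-N-methyl-3,5-bis{[2-(trimethylsilyl)ethoxy]methoxy}benzamide; 4 8-bromooct-1-ene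
Product: 6 1-ArB-non-8-en-1-one, via oct-7-en-1-ylmagnesium bromide 5 (not isolated)
Conditions: 4 (1.4 equiv), Mg, THF, 40 °C; then 3, THF, 0 °C; aq NH4Cl
Reagents that add atoms: none
Why: In this Weinreb ketone synthesis the five-membered magnesium chelate formed on Grignard addition should hold until work-up, which excludes over-addition, while the terminal alkene is carried as a masked aldehyde.

Step 4
Reactants: 6 1-ArB-non-8-en-1-one
Product: 7 (1R)-1-ArB-non-8-en-1-ol
Conditions: RuCl(p-cymene)[(R,R)-TsDPEN] (1 mol %), HCO2H/Et3N (5:2), EtOAc, 30 °C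
Reagents that add atoms: none
Why: Noyori asymmetric transfer hydrogenation of an aryl n-alkyl ketone with the (R,R)-diamine ruthenium hydride, whose cymene ligand orients ring B by a CH/π contact, should deliver hydride to the face that gives the (R) carbinol and leaves the terminal alkene and the aryl bromide untouched, which a borane reductant would not.

Step 5
Reactants: 7 (1R)-1-ArB-non-8-en-1-ol
Product: 8 {[(1R)-1-ArB-non-8-en-1-yl]oxy}tri(propan-2-yl)silane
Conditions: TIPSOTf (1.3 equiv), 2,6-lutidine (2 equiv), CH2Cl2, −78 to 0 °C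
Reagents that add atoms: triisopropylsilyl trifluoromethanesulfonate, CC(C)[Si](OS(=O)(=O)C(F)(F)F)(C(C)C)C(C)C
Why: O-Silylation with a silyl triflate and a hindered pyridine base takes place at oxygen with retention at carbon, and the TIPS ether is chosen as the common silyl ether most resistant to the hot hydroxide of step 13.

Step 6
Reactants: 8 {[(1R)-1-ArB-non-8-en-1-yl]oxy}tri(propan-2-yl)silane
Product: 10 (8R)-8-ArB-8-[(triisopropylsilyl)oxy]octanal, via the vicinal diol 9 (not isolated)
Conditions: OsO4 (2 mol %), NaIO4 (4 equiv), 2,6-lutidine (2 equiv), dioxane/H2O 3:1, 23 °C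
Reagents that add atoms: sodium periodate, [Na+].[O-]I(=O)(=O)=O
Why: Lemieux–Johnson oxidation (osmylation of the only alkene, then periodate cleavage of the diol) should shorten the chain by one carbon to the aldehyde, and it is placed before the Z alkene exists so that no second alkene can compete.

Step 7
Reactants: 11 7-bromoheptanoic acid
Product: 12 (6-carboxyhexyl)triphenylphosphonium bromide
Conditions: PPh3 (1.1 equiv), MeCN, reflux
Reagents that add atoms: triphenylphosphine, c1ccc(cc1)P(c1ccccc1)c1ccccc1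
Why: SN2 quaternisation of triphenylphosphine by the primary bromide should give the crystalline phosphonium salt.

Step 8
Reactants: 10 (8R)-8-ArB-8-[(triisopropylsilyl)oxy]octanal; 12 (6-carboxyhexyl)triphenylphosphonium bromide
Product: 14 (7Z,15R)-15-ArB-15-[(triisopropylsilyl)oxy]pentadec-7-enoic acid, via the sodium ylide carboxylate 13 (not isolated)
Conditions: 12 (1.5 equiv), NaN(SiMe3)2 (3.0 equiv), THF, 0 °C; then 10, −78 to 23 °C; 0.5 M HCl to pH 4, 0 °C
Reagents that add atoms: none
Why: Wittig olefination with a non-stabilised ylide under lithium-free conditions passes through the kinetically preferred cis-oxaphosphetane and should therefore give the Z alkene, the acid being carried as its sodium carboxylate.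

Step 9
Reactants: 14 (7Z,15R)-15-ArB-15-[(triisopropylsilyl)oxy]pentadec-7-enoic acid
Product: 16 (7Z,15R)-15-ArB-N-methoxy-N-methyl-15-[(triisopropylsilyl)oxy]pentadec-7-enamide, via the acyl imidazolide 15 (not isolated)
Conditions: CDI (1.2 equiv), CH2Cl2, 23 °C; then MeNH(OMe)·HCl (1.5 equiv), 23 °C
Reagents that add atoms: N,O-dimethylhydroxylamine hydrochloride, CNOC.Cl
Why: CDI-mediated amide coupling turns the acid into a Weinreb amide, an acyl donor whose tetrahedral adduct does not collapse in the flask and so can neither over-react with nor protonate the dianion used in step 11.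

Step 10
Reactants: 17 2,2,6-trimethyl-4H-1,3-dioxin-4-one
Product: 19 2,2-dimethyl-6-(2-oxopropyl)-4H-1,3-dioxin-4-one, via the lithium dienolate 18 (not isolated)
Conditions: 17 (2.0 equiv), LiN(SiMe3)2 (2.0 equiv), THF, −78 °C; then AcCl (1.0 equiv), −78 °C; aq NH4Cl
Reagents that add atoms: acetyl chloride, CC(Cl)=O
Why: Claisen-type vinylogous C-acylation of the dioxinone dienolate at its exocyclic carbon should give the keto-dioxinone, half of the dienolate serving as the base that takes up the more acidic product and returning as recoverable 17.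

Step 11
Reactants: 16 (7Z,15R)-15-ArB-N-methoxy-N-methyl-15-[(triisopropylsilyl)oxy]pentadec-7-enamide; 19 2,2-dimethyl-6-(2-oxopropyl)-4H-1,3-dioxin-4-one
Product: 21 6-{(10Z,18R)-18-ArB-2,4-dioxo-18-[(triisopropylsilyl)oxy]octadec-10-en-1-yl}-2,2-dimethyl-4H-1,3-dioxin-4-one, via the dilithium dianion 20 (not isolated)
Conditions: 19 (2.2 equiv), LiN(iPr)2 (4.4 equiv), THF, −78 °C; then 16, −78 to −20 °C; aq NH4Cl
Reagents that add atoms: none
Why: Claisen-type C-acylation of a 1,3-dicarbonyl dianion occurs at its terminal, more basic carbon, and the Weinreb chelate should keep the new tricarbonyl array masked until the cold quench.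

Step 12
Reactants: 21 6-{(10Z,18R)-18-ArB-2,4-dioxo-18-[(triisopropylsilyl)oxy]octadec-10-en-1-yl}-2,2-dimethyl-4H-1,3-dioxin-4-one
Product: 25 methyl 2-{(6Z,14R)-14-ArB-14-[(triisopropylsilyl)oxy]tetradec-6-en-1-yl}-4,6-dihydroxybenzoate, via the acylketene 22 (not isolated), via the triketo methyl ester 23 (not isolated), via the cyclic aldol 24 (not isolated)
Conditions: PhMe/MeOH 10:1, sealed tube, 110 °C; evaporate; Cs2CO3 (2 equiv), MeOH, 23 °C; then AcOH (5 equiv), 23 °C
Reagents that add atoms: methanol, CO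
Why: Heating drives a retro-hetero-Diels–Alder loss of acetone from the dioxinone to the acylketene 22, which methanol captures as the 3,5,7-triketo ester 23; Cs2CO3 then enolises C2, the carbon between the ester and the C3 ketone, and this carbon adds to the chain-bearing C7 ketone to give the carbocyclic aldol 24, which loses water and tautomerises to the aromatic resorcylate 25 (the closest known reaction type is dioxinone thermolysis with alcohol capture followed by base-mediated aldol aromatisation of a triketo ester). Ring A closes by a 6-(enolendo)-exo-trig aldol addition, and the C2–C7 bond is the only new skeletal bond. No stereocentre is created, because the carbinol carbon of 24 becomes aromatic, and the (R)-silyloxy centre and the Z alkene lie far from every acidic site. The step needs the aldol mode (C2 onto C7) to win over Claisen closure (C6 onto the ester carbon, which would give an acylphloroglucinol) and over O-cyclisation to a pyranone; capture of the ketene as a simple, weakly electrophilic methyl ester and a mild carbonate base at 23 °C, under which the doubly activated C2 is the nucleophile, should secure this. The acetic acid finish completes the dehydration without acid strong enough to disturb the SEM acetals or the benzylic TIPS ether.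

Step 13
Reactants: 25 methyl 2-{(6Z,14R)-14-ArB-14-[(triisopropylsilyl)oxy]tetradec-6-en-1-yl}-4,6-dihydroxybenzoate
Product: 27 5-{(6Z,14R)-14-ArB-14-[(triisopropylsilyl)oxy]tetradec-6-en-1-yl}benzene-1,3-diol, via the resorcylic acid 26 (not isolated)
Conditions: KOH (15 equiv), MeOH/H2O 3:1 (degassed), 80 °C; then 1 M HCl to pH 4, 0 °C
Reagents that add atoms: none
Why: Saponification of the hindered salicylate-type ester followed by protodecarboxylation of the 2,4-dihydroxybenzoic acid (reverse Kolbe–Schmitt, ipso protonation ortho and para to the two oxygens) should occur in the same hot alkaline pot and leave a resorcinol with two equivalent hydroxyls, while the SEM acetals, the TIPS ether, the aryl bromide and the Z alkene are inert to hydroxide.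

Step 14
Reactants: 27 5-{(6Z,14R)-14-ArB-14-[(triisopropylsilyl)oxy]tetradec-6-en-1-yl}benzene-1,3-diol
Product: 28 the SEM- and TIPS-protected 22-membered macrocyclic diaryl ether
Conditions: CuI (copper iodide, 30 mol %), picolinic acid (60 mol %), K3PO4 (4 equiv), DMSO/1,4-dioxane 1:1 (degassed), 100 °C, slow addition of 27 over 12 h to 2 mM
Reagents that add atoms: none
Why: Intramolecular Ullmann diaryl ether synthesis, in which the copper phenoxide of ring A engages the ring B C–Br bond and C–O reductive elimination closes the unstrained 22-membered ring, should be favoured over oligomerisation at high dilution, and because the two ring A hydroxyls are equivalent either one gives the same product.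

Step 15
Reactants: 28 the SEM- and TIPS-protected 22-membered macrocyclic diaryl ether
Product: 29 the target CNP0316989.2
Conditions: Bu4NF (10 equiv), ethylenediamine (5 equiv), THF/DMPU 4:1 (degassed), 60 °C; then AcOH, aq NH4Cl
Reagents that add atoms: none
Why: Fluoride-mediated desilylation cleaves the TIPS ether directly and triggers the fragmentation of both aryl SEM ethers (loss of Me3SiF, ethene and formaldehyde, the last scavenged by the diamine), so all three hydroxyls should be freed in one operation without acid that could ionise the benzylic carbinol.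

Compound list
1 | methyl 4-bromo-3,5-dihydroxybenzoate | COC(=O)c1cc(O)c(Br)c(O)c1 | starting material
2 | methyl 4-bromo-3,5-bis{[2-(trimethylsilyl)ethoxy]methoxy}benzoate | COC(=O)c1cc(OCOCC[Si](C)(C)C)c(Br)c(OCOCC[Si](C)(C)C)c1 | intermediate
3 | 4-bromo-N-methoxy-N-methyl-3,5-bis{[2-(trimethylsilyl)ethoxy]methoxy}benzamide | CON(C)C(=O)c1cc(OCOCC[Si](C)(C)C)c(Br)c(OCOCC[Si](C)(C)C)c1 | intermediate
4 | 8-bromooct-1-ene | C=CCCCCCCBr | starting material
5 | oct-7-en-1-ylmagnesium bromide (not isolated) | C=CCCCCCC[Mg]Br | intermediate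
6 | 1-ArB-non-8-en-1-one | C=CCCCCCCC(=O)c1cc(OCOCC[Si](C)(C)C)c(Br)c(OCOCC[Si](C)(C)C)c1 | intermediate
7 | (1R)-1-ArB-non-8-en-1-ol | C[Si](C)(C)CCOCOc1cc(cc(OCOCC[Si](C)(C)C)c1Br)[C@H](O)CCCCCCC=C | intermediate
8 | {[(1R)-1-ArB-non-8-en-1-yl]oxy}tri(propan-2-yl)silane | C[Si](C)(C)CCOCOc1cc(cc(OCOCC[Si](C)(C)C)c1Br)[C@H](O[Si](C(C)C)(C(C)C)C(C)C)CCCCCCC=C | intermediate
9 | (9R)-9-ArB-9-[(triisopropylsilyl)oxy]nonane-1,2-diol, both C2 epimers (not isolated) | C[Si](C)(C)CCOCOc1cc(cc(OCOCC[Si](C)(C)C)c1Br)[C@H](O[Si](C(C)C)(C(C)C)C(C)C)CCCCCCC(O)CO | intermediate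
10 | (8R)-8-ArB-8-[(triisopropylsilyl)oxy]octanal | C[Si](C)(C)CCOCOc1cc(cc(OCOCC[Si](C)(C)C)c1Br)[C@H](O[Si](C(C)C)(C(C)C)C(C)C)CCCCCCC=O | intermediate
11 | 7-bromoheptanoic acid | OC(=O)CCCCCCBr | starting material
12 | (6-carboxyhexyl)triphenylphosphonium bromide | OC(=O)CCCCCC[P+](c1ccccc1)(c1ccccc1)c1ccccc1.[Br-] | intermediate
13 | sodium 7-(triphenylphosphoranylidene)heptanoate (not isolated) | [Na+].[O-]C(=O)CCCCCC=P(c1ccccc1)(c1ccccc1)c1ccccc1 | intermediate
14 | (7Z,15R)-15-ArB-15-[(triisopropylsilyl)oxy]pentadec-7-enoic acid | C[Si](C)(C)CCOCOc1cc(cc(OCOCC[Si](C)(C)C)c1Br)[C@H](O[Si](C(C)C)(C(C)C)C(C)C)CCCCCC/C=C\CCCCCC(=O)O | intermediate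
15 | 1-[(7Z,15R)-15-ArB-15-[(triisopropylsilyl)oxy]pentadec-7-enoyl]-1H-imidazole (not isolated) | C[Si](C)(C)CCOCOc1cc(cc(OCOCC[Si](C)(C)C)c1Br)[C@H](O[Si](C(C)C)(C(C)C)C(C)C)CCCCCC/C=C\CCCCCC(=O)n1ccnc1 | intermediate
16 | (7Z,15R)-15-ArB-N-methoxy-N-methyl-15-[(triisopropylsilyl)oxy]pentadec-7-enamide | C[Si](C)(C)CCOCOc1cc(cc(OCOCC[Si](C)(C)C)c1Br)[C@H](O[Si](C(C)C)(C(C)C)C(C)C)CCCCCC/C=C\CCCCCC(=O)N(C)OC | intermediate
17 | 2,2,6-trimethyl-4H-1,3-dioxin-4-one | CC1=CC(=O)OC(C)(C)O1 | starting material
18 | lithium 2,2-dimethyl-6-methylidene-6H-1,3-dioxin-4-olate (not isolated) | [Li+].C=C1C=C([O-])OC(C)(C)O1 | intermediate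
19 | 2,2-dimethyl-6-(2-oxopropyl)-4H-1,3-dioxin-4-one | CC(=O)CC1=CC(=O)OC(C)(C)O1 | intermediate
20 | dilithium dienediolate (dianion) of 19 (not isolated) | [Li+].[Li+].C=C([O-])C=C1C=C([O-])OC(C)(C)O1 | intermediate
21 | 6-{(10Z,18R)-18-ArB-2,4-dioxo-18-[(triisopropylsilyl)oxy]octadec-10-en-1-yl}-2,2-dimethyl-4H-1,3-dioxin-4-one | C[Si](C)(C)CCOCOc1cc(cc(OCOCC[Si](C)(C)C)c1Br)[C@H](O[Si](C(C)C)(C(C)C)C(C)C)CCCCCC/C=C\CCCCCC(=O)CC(=O)CC1=CC(=O)OC(C)(C)O1 | intermediate
22 | (13Z,21R)-21-ArB-21-[(triisopropylsilyl)oxy]henicosa-1,13-diene-1,3,5,7-tetrone, the acylketene (not isolated) | C[Si](C)(C)CCOCOc1cc(cc(OCOCC[Si](C)(C)C)c1Br)[C@H](O[Si](C(C)C)(C(C)C)C(C)C)CCCCCC/C=C\CCCCCC(=O)CC(=O)CC(=O)C=C=O | intermediate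
23 | methyl (13Z,21R)-21-ArB-3,5,7-trioxo-21-[(triisopropylsilyl)oxy]henicos-13-enoate (not isolated) | C[Si](C)(C)CCOCOc1cc(cc(OCOCC[Si](C)(C)C)c1Br)[C@H](O[Si](C(C)C)(C(C)C)C(C)C)CCCCCC/C=C\CCCCCC(=O)CC(=O)CC(=O)CC(=O)OC | intermediate
24 | methyl 2-{(6Z,14R)-14-ArB-14-[(triisopropylsilyl)oxy]tetradec-6-en-1-yl}-2-hydroxy-4,6-dioxocyclohexane-1-carboxylate, ring epimers (not isolated) | C[Si](C)(C)CCOCOc1cc(cc(OCOCC[Si](C)(C)C)c1Br)[C@H](O[Si](C(C)C)(C(C)C)C(C)C)CCCCCC/C=C\CCCCCC1(O)CC(=O)CC(=O)C1C(=O)OC | intermediate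
25 | methyl 2-{(6Z,14R)-14-ArB-14-[(triisopropylsilyl)oxy]tetradec-6-en-1-yl}-4,6-dihydroxybenzoate | C[Si](C)(C)CCOCOc1cc(cc(OCOCC[Si](C)(C)C)c1Br)[C@H](O[Si](C(C)C)(C(C)C)C(C)C)CCCCCC/C=C\CCCCCc1cc(O)cc(O)c1C(=O)OC | intermediate
26 | 2-{(6Z,14R)-14-ArB-14-[(triisopropylsilyl)oxy]tetradec-6-en-1-yl}-4,6-dihydroxybenzoic acid (not isolated) | C[Si](C)(C)CCOCOc1cc(cc(OCOCC[Si](C)(C)C)c1Br)[C@H](O[Si](C(C)C)(C(C)C)C(C)C)CCCCCC/C=C\CCCCCc1cc(O)cc(O)c1C(=O)O | intermediate
27 | 5-{(6Z,14R)-14-ArB-14-[(triisopropylsilyl)oxy]tetradec-6-en-1-yl}benzene-1,3-diol | C[Si](C)(C)CCOCOc1cc(cc(OCOCC[Si](C)(C)C)c1Br)[C@H](O[Si](C(C)C)(C(C)C)C(C)C)CCCCCC/C=C\CCCCCc1cc(O)cc(O)c1 | intermediate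
28 | protected macrocycle: ring A (C1 aryl ether oxygen, C3 OH, C5 chain) joined through the C1 oxygen to C4 of ring B (C3 and C5 SEM-oxy) and through the chain ring A C5–(CH2)5–(Z)-CH=CH–(CH2)6–(R)-CH(OTIPS)–ring B C1; 22-membered ring | Oc1cc2cc(c1)Oc1c(OCOCC[Si](C)(C)C)cc(cc1OCOCC[Si](C)(C)C)[C@H](O[Si](C(C)C)(C(C)C)C(C)C)CCCCCC/C=C\CCCCC2 | intermediate
29 | CNP0316989.2: the same macrocycle with free hydroxyls at ring A C3, ring B C3 and C5 and the (R) benzylic carbinol, Z alkene | Oc1cc2cc(c1)Oc1c(O)cc(cc1O)[C@H](O)CCCCCC/C=C\CCCCC2 | target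

Total step count: 15. Longest linear sequence: 13 steps (steps 1–6, 8, 9, 11–15); steps 7 and 10 are side branches.

Steps most likely to fail

Step 14. Oxidative addition of the copper phenoxide at a C–Br bond flanked by two alkoxy groups is slow, so intermolecular etherification and hydrodebromination may overtake ring closure. The fallback sets out from 27 and makes the same C–O bond by a Buchwald–Hartwig etherification: Pd(OAc)2, 2-di-tert-butylphosphino-2′,4′,6′-triisopropylbiphenyl, K3PO4, toluene, 100 °C, slow addition to 2 mM. The bulky biarylphosphine is designed to force oxidative addition of zerovalent palladium into hindered aryl bromides and the subsequent C–O reductive elimination. It returns to the route at 28 and makes no new compound.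

Step 12. The acylketene or the open triketo ester may be diverted into O-cyclisation to a pyranone or into Claisen closure, or silyl and acetal groups may be lost in the acid finish. The fallback sets out from 21 and omits the thermolysis. Et3N in CH2Cl2 at 23 °C (then silica gel) should bring about the aldol closure on the intact dioxinone, whose ring CH carbon adds to the chain ketone. This gives the acetonide-bridged resorcylate 5-{(6Z,14R)-14-ArB-14-[(triisopropylsilyl)oxy]tetradec-6-en-1-yl}-7-hydroxy-2,2-dimethyl-4H-1,3-benzodioxin-4-one F1. Its ester carbon is locked in the ring, so neither ketene chemistry nor Claisen closure is possible. KOH in MeOH/H2O at 80 °C then opens the acetonide lactone and decarboxylates, and the route is rejoined at 27.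

Step 11. C-Acylation may stay incomplete because the dianion is consumed by proton transfer, O-acylation may compete, or the polycarbonyl product may cyclise on work-up. The fallback sets out from 16. Reduction with iBu2AlH (THF, −78 °C) should give the aldehyde (7Z,15R)-15-ArB-15-[(triisopropylsilyl)oxy]pentadec-7-enal F2. Aldol addition of the dianion 20 (from 19, LiN(iPr)2, THF, −78 °C) to this more electrophilic carbonyl gives the β-hydroxy keto-dioxinone 6-{(10Z,18R)-18-ArB-4-hydroxy-2-oxo-18-[(triisopropylsilyl)oxy]octadec-10-en-1-yl}-2,2-dimethyl-4H-1,3-dioxin-4-one F3 as a mixture of carbinol epimers. Dess–Martin periodinane (CH2Cl2, 23 °C) oxidises it to 21, where the route resumes.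

Further compounds
F0 | step 14 | none | none
F1 | step 12 | 5-{(6Z,14R)-14-ArB-14-[(triisopropylsilyl)oxy]tetradec-6-en-1-yl}-7-hydroxy-2,2-dimethyl-4H-1,3-benzodioxin-4-one | C[Si](C)(C)CCOCOc1cc(cc(OCOCC[Si](C)(C)C)c1Br)[C@H](O[Si](C(C)C)(C(C)C)C(C)C)CCCCCC/C=C\CCCCCc1cc(O)cc2OC(C)(C)OC(=O)c12
F2 | step 11 | (7Z,15R)-15-ArB-15-[(triisopropylsilyl)oxy]pentadec-7-enal | C[Si](C)(C)CCOCOc1cc(cc(OCOCC[Si](C)(C)C)c1Br)[C@H](O[Si](C(C)C)(C(C)C)C(C)C)CCCCCC/C=C\CCCCCC=O
F3 | step 11 | 6-{(10Z,18R)-18-ArB-4-hydroxy-2-oxo-18-[(triisopropylsilyl)oxy]octadec-10-en-1-yl}-2,2-dimethyl-4H-1,3-dioxin-4-one, both C4 carbinol epimers | C[Si](C)(C)CCOCOc1cc(cc(OCOCC[Si](C)(C)C)c1Br)[C@H](O[Si](C(C)C)(C(C)C)C(C)C)CCCCCC/C=C\CCCCCC(O)CC(=O)CC1=CC(=O)OC(C)(C)O1
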